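**Strategy.** The route rests on making the α-methylene-γ-lactone last. In the final C–C-forming step one molecule of CO is inserted between O6 and C11 of a homopropargylic alcohol. The free C6 hydroxyl and the trans-disposed C7 ethynyl group (C11≡C13) on the ten-membered ring C1–C10 are joined through the new carbonyl C12. This closes the five-membered lactone ring (O6, C6, C7, C11, C12) and leaves C13 as the exocyclic methylene. The precursor is the fully functionalised cyclodecene 32: ring-cis C1=C10 enoate, C4 exomethylene, C8 angelate, C5 oxygen masked as a PMB ether. It is built by allenylzinc fragment coupling and Horner–Wadsworth–Emmons ring closure.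

Key step: step 21

Remark on the chemistry: locants are those of the germacrane skeleton of the target (ring C1–C10, lactone carbons C11–C13, ester carbon C14, exocyclic methylene C15); the propargylation in step 12 is assumed to follow its usual course (anti SN2′ palladation, retentive transmetalation to zinc, syn SE2′ addition).

Abbreviations: PMB = 4-methoxybenzyl, TBS = tert-butyldimethylsilyl, TBDPS = tert-butyldiphenylsilyl, Ms = methanesulfonyl, Ts = 4-toluenesulfonyl, angelate = (Z)-2-methylbut-2-enoate.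

**Fragment A (C1–C6, C15)**

Step 1
Reactants: 1 methyl (R)-2,2-dimethyl-1,3-dioxolane-4-carboxylate
Product: 2 (R)-N-methoxy-N,2,2-trimethyl-1,3-dioxolane-4-carboxamide
Conditions: MeNH(OMe)·HCl, i-PrMgCl, THF, −20 °C
Reagents that add atoms: N,O-dimethylhydroxylamine hydrochloride, CNOC.Cl
Why: Aminolysis of the ester by the chloromagnesium amide (Weinreb amide formation) proceeds at low temperature without enolising the α-alkoxy centre, which becomes C5 in one half of the material and C8 in the other.

Step 2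
Reactants: 3 3-bromopropan-1-ol
Product: 4 (3-bromopropoxy)(tert-butyl)diphenylsilane
Conditions: TBDPSCl, imidazole, CH2Cl2, 0 °C → rt
Reagents that add atoms: tert-butyl(chloro)diphenylsilane, CC(C)(C)[Si](Cl)(c1ccccc1)c1ccccc1
Why: Standard silylation of a primary alcohol; the TBDPS ether is chosen because it has to survive the two aqueous acetic acid steps (5 and 14) and leaves together with the C6 silyl ether in step 18.

Step 3
Reactants: 4 (3-bromopropoxy)(tert-butyl)diphenylsilane; 2 (R)-N-methoxy-N,2,2-trimethyl-1,3-dioxolane-4-carboxamide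
Product: 6 ketone 4-[(tert-butyldiphenylsilyl)oxy]-1-[(4R)-2,2-dimethyl-1,3-dioxolan-4-yl]butan-1-one, via alkylmagnesium bromide 5 (not isolated)
Conditions: 4, Mg, THF, 40 °C; then 2, THF, 0 °C
Reagents that add atoms: none
Why: Grignard addition to a Weinreb amide stops at the ketone because the magnesium chelate of the tetrahedral adduct collapses only on work-up; this joins C3 to C4.

Step 4
Reactants: 6 ketone 4-[(tert-butyldiphenylsilyl)oxy]-1-[(4R)-2,2-dimethyl-1,3-dioxolan-4-yl]butan-1-one
Product: 7 (4S)-4-{5-[(tert-butyldiphenylsilyl)oxy]pent-1-en-2-yl}-2,2-dimethyl-1,3-dioxolane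
Conditions: Ph3PCH3Br, KOt-Bu, THF, 0 °C
Reagents that add atoms: methyltriphenylphosphonium bromide, C[P+](c1ccccc1)(c1ccccc1)c1ccccc1.[Br-]
Why: Wittig methylenation of the unhindered ketone installs C15; the non-stabilised ylide adds faster than it enolises the α-alkoxy ketone, so C5 keeps its configuration.

Step 5
Reactants: 7 (4S)-4-{5-[(tert-butyldiphenylsilyl)oxy]pent-1-en-2-yl}-2,2-dimethyl-1,3-dioxolane
Product: 8 (2S)-6-[(tert-butyldiphenylsilyl)oxy]-3-methylidenehexane-1,2-diol
Conditions: AcOH/H2O (4:1), 40 °C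
Reagents that add atoms: none
Why: Acid hydrolysis of the terminal isopropylidene ketal; the TBDPS ether and the 1,1-disubstituted alkene are stable to aqueous acetic acid.

Step 6
Reactants: 8 (2S)-6-[(tert-butyldiphenylsilyl)oxy]-3-methylidenehexane-1,2-diol
Product: 9 (4S)-4-{5-[(tert-butyldiphenylsilyl)oxy]pent-1-en-2-yl}-2-(4-methoxyphenyl)-1,3-dioxolane (both epimers at the acetal carbon)
Conditions: 4-MeOC6H4CH(OMe)2, PPTS (cat.), CH2Cl2, rt
Reagents that add atoms: 4-methoxybenzaldehyde dimethyl acetal, COc1ccc(C(OC)OC)cc1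
Why: Acid-catalysed transacetalisation gives the 4-methoxybenzylidene acetal; the configuration at the acetal carbon is of no consequence for step 7.

Step 7
Reactants: 9 (4S)-4-{5-[(tert-butyldiphenylsilyl)oxy]pent-1-en-2-yl}-2-(4-methoxyphenyl)-1,3-dioxolane
Product: 10 (2S)-6-[(tert-butyldiphenylsilyl)oxy]-2-[(4-methoxybenzyl)oxy]-3-methylidenehexan-1-ol
Conditions: i-Bu2AlH, CH2Cl2, −78 → 0 °C
Reagents that add atoms: none
Why: Regioselective reductive opening of the benzylidene-type acetal: the aluminium hydride coordinates the less hindered primary oxygen and cleaves its C–O bond, which leaves the PMB group on the secondary O5 (a group that can chelate zinc in step 12 and outlasts fluoride and the carbonylation medium) and frees the C6 hydroxyl.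

Step 8
Reactants: 10 (2S)-6-[(tert-butyldiphenylsilyl)oxy]-2-[(4-methoxybenzyl)oxy]-3-methylidenehexan-1-ol
Product: 11 (2S)-6-[(tert-butyldiphenylsilyl)oxy]-2-[(4-methoxybenzyl)oxy]-3-methylidenehexanal (the formyl carbon is C6)
Conditions: Dess–Martin periodinane, NaHCO3, CH2Cl2, 0 °C
Reagents that add atoms: none
Why: Dess–Martin oxidation under buffered, non-basic conditions gives the α-alkoxy β,γ-unsaturated aldehyde without epimerisation at C5 or migration of the double bond into conjugation; 11 is used at once.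

**Fragment B (C7–C9, C11, C13)**

Step 9
Reactants: 12 ethynyltrimethylsilane; 2 (R)-N-methoxy-N,2,2-trimethyl-1,3-dioxolane-4-carboxamide
Product: 14 ynone 1-[(4R)-2,2-dimethyl-1,3-dioxolan-4-yl]-3-(trimethylsilyl)prop-2-yn-1-one, via lithium acetylide 13 (not isolated)
Conditions: 12, n-BuLi, THF, −78 °C; then 2, −78 → 0 °C
Reagents that add atoms: none
Why: Acylation of the lithium acetylide by the Weinreb amide gives the ynone and brings in C11 and C13.

Step 10
Reactants: 14 ynone 1-[(4R)-2,2-dimethyl-1,3-dioxolan-4-yl]-3-(trimethylsilyl)prop-2-yn-1-one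
Product: 16 (1S)-1-[(4R)-2,2-dimethyl-1,3-dioxolan-4-yl]prop-2-yn-1-ol, via silylated alkynol 15 (not isolated)
Conditions: Ru[(R,R)-TsNCH(Ph)CH(Ph)NH](p-cymene) (2 mol %), i-PrOH, rt; then K2CO3 (cat.), MeOH, rt
Reagents that add atoms: none
Why: Noyori transfer hydrogenation reduces the ynone under catalyst control, the (R,R)-ligand delivering hydride to the face that gives the (S)-carbinol (O7 and O8 anti), and methanolysis then removes the C-silyl group in the same flask.

Step 11
Reactants: 16 (1S)-1-[(4R)-2,2-dimethyl-1,3-dioxolan-4-yl]prop-2-yn-1-ol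
Product: 17 (1S)-1-[(4R)-2,2-dimethyl-1,3-dioxolan-4-yl]prop-2-yn-1-yl methanesulfonate
Conditions: MsCl, Et3N, CH2Cl2, −78 °C
Reagents that add atoms: methanesulfonyl chloride, CS(=O)(=O)Cl
Why: O-Sulfonylation of the propargylic alcohol, with retention at C7, provides the leaving group for step 12.

**Coupling, elaboration and ring closure**

Step 12
Reactants: 17 (1S)-1-[(4R)-2,2-dimethyl-1,3-dioxolan-4-yl]prop-2-yn-1-yl methanesulfonate; 11 (2S)-6-[(tert-butyldiphenylsilyl)oxy]-2-[(4-methoxybenzyl)oxy]-3-methylidenehexanal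
Product: 19 (5S,6S,7S,8S)-1-(tert-butyldiphenylsilyloxy)-7-ethynyl-8,9-(isopropylidenedioxy)-5-(4-methoxybenzyloxy)-4-methylidenenonan-6-ol, via allenyl(ethyl)zinc 18 (not isolated)
Conditions: Pd(OAc)2 (5 mol %), PPh3 (5 mol %), Et2Zn (3 equiv), THF, −78 → −20 °C
Reagents that add atoms: none
Why: Marshall–Tamaru propargylation: zerovalent palladium ionises the mesylate in an anti SN2′ sense, Et2Zn transmetalates to the configurationally defined allenylzinc 18, and its addition through a cyclic SE2′ transition state forms C6–C7; the axial chirality fixes C7, the anti preference of the cyclic transition state fixes C6, and chelation of zinc by the C5 PMB ether directs attack to the same aldehyde face (5,6-syn), so reagent and substrate control should reinforce each other.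

Step 13
Reactants: 19 (5S,6S,7S,8S)-1-(tert-butyldiphenylsilyloxy)-7-ethynyl-8,9-(isopropylidenedioxy)-5-(4-methoxybenzyloxy)-4-methylidenenonan-6-ol
Product: 20 6-O-tert-butyldimethylsilyl ether of 19 (5S,6S,7R,8S)
Conditions: TBSOTf, 2,6-lutidine, CH2Cl2, −40 → 0 °C
Reagents that add atoms: tert-butyldimethylsilyl trifluoromethanesulfonate, CC(C)(C)[Si](C)(C)OS(=O)(=O)C(F)(F)F
Why: Silylation of the hindered secondary hydroxyl with the silyl triflate blocks O6, so that only O8 can be acylated in step 16.

Step 14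
Reactants: 20 6-O-tert-butyldimethylsilyl ether of 19
Product: 21 (5S,6S,7R,8S)-6-(tert-butyldimethylsilyloxy)-1-(tert-butyldiphenylsilyloxy)-7-ethynyl-5-(4-methoxybenzyloxy)-4-methylidenenonane-8,9-diol
Conditions: AcOH/THF/H2O (3:1:1), 40 °C
Reagents that add atoms: none
Why: Hydrolysis of the terminal isopropylidene ketal under conditions that the hindered secondary TBS ether, the TBDPS ether and the PMB ether tolerate.

Step 15
Reactants: 21 (5S,6S,7R,8S)-6-(tert-butyldimethylsilyloxy)-1-(tert-butyldiphenylsilyloxy)-7-ethynyl-5-(4-methoxybenzyloxy)-4-methylidenenonane-8,9-diol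
Product: 22 9-O-(4-toluenesulfonate) of 21 (5S,6S,7R,8S)
Conditions: TsCl, Bu2SnO (cat.), Et3N, CH2Cl2, rt
Reagents that add atoms: 4-toluenesulfonyl chloride, Cc1ccc(cc1)S(=O)(=O)Cl
Why: Tin-catalysed sulfonylation through the stannylene acetal is selective for the primary hydroxyl of a terminal 1,2-diol.

Step 16
Reactants: 22 9-O-(4-toluenesulfonate) of 21; 23 angelic acid
Product: 25 8-O-angelate of 22 (5S,6S,7R,8S), via mixed anhydride 24 (not isolated)
Conditions: 23, 2,4,6-Cl3C6H2COCl, i-Pr2NEt, toluene, rt; then 22, 70 °C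
Reagents that add atoms: none
Why: Yamaguchi-type esterification through the mixed anhydride, run with a hindered amine and no nucleophilic catalyst, acylates the secondary O8 with angelic acid without isomerisation to the tiglate, and the amine is too weak a base to close the hydroxy tosylate to an epoxide.

Step 17
Reactants: 25 8-O-angelate of 22; 26 trimethyl phosphonoacetate
Product: 29 methyl 2-(dimethoxyphosphoryl)alkanoate in which C10 of the phosphonoacetate is bonded to C9 in place of the tosylate of 25 (5S,6S,7R,8R; both C10 epimers), via sodium phosphonoacetate 27 (not isolated), via iodide 28 (not isolated)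
Conditions: 26, NaH, DMF, 0 °C; then 25, NaI, 60 °C
Reagents that add atoms: none
Why: SN2 alkylation of the soft phosphonoacetate anion at the primary C9, through the iodide formed in situ (Finkelstein exchange), forms C9–C10; the stabilised carbanion does not attack the hindered angelate, and the two C10 epimers converge in step 20.

Step 18
Reactants: 29 C9-alkylated phosphonoacetate
Product: 30 1,6-diol of 29 (5S,6S,7S,8R; both C10 epimers)
Conditions: HF·pyridine, pyridine, THF, 0 °C → rt
Reagents that add atoms: none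
Why: Acidic fluoride cleaves the primary TBDPS and the secondary TBS ether without base, so the angelate neither migrates to O6 nor is cleaved.

Step 19
Reactants: 30 1,6-diol
Product: 31 C1 aldehyde of 30 (5S,6S,7S,8R; both C10 epimers)
Conditions: TEMPO (cat.), PhI(OAc)2, CH2Cl2, rt
Reagents that add atoms: none
Why: Oxoammonium (TEMPO) oxidation is selective for the primary C1 hydroxyl over the hindered secondary C6 hydroxyl and leaves the alkyne, the alkenes and the PMB ether untouched.

Step 20
Reactants: 31 C1 aldehyde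
Product: 32 ten-membered ethynyl carbinol: methyl (5S,6S,7S,8R)-8-(angeloyloxy)-7-ethynyl-6-hydroxy-5-(4-methoxybenzyloxy)-4-methylidenecyclodec-1(10)-ene-10-carboxylate with ring-cis C1=C10 (ester trans to C2)
Conditions: LiCl, i-Pr2NEt, MeCN, rt, slow addition to a final concentration of 1 mM
Reagents that add atoms: none
Why: Intramolecular Horner–Wadsworth–Emmons olefination under Masamune–Roush conditions at high dilution forms C1=C10; the intrinsic preference of α-substituted phosphonoacetates for the isomer with the ester trans to the aldehyde-derived chain coincides with the ring-cis geometry favoured in a cyclodecene, and the mild amine base leaves the free C6 hydroxyl and the angelate alone.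

Step 21
Reactants: 32 ten-membered ethynyl carbinol
Product: 33 5-O-(4-methoxybenzyl) ether of the target (5S,6S,7R,8R): trans-fused α-methylene-γ-lactone on the cyclodecene
Conditions: PdCl2 (10 mol %), PPh3 (20 mol %), SnCl2 (10 mol %), CO (7 atm), MeCN, 75 °C
Reagents that add atoms: carbon monoxide, [C-]#[O+]
Why: The C6 hydroxyl, CO and PdCl2(PPh3)2/SnCl2 form an alkoxycarbonyl complex of divalent palladium; syn insertion of the C11≡C13 triple bond into its Pd–C bond closes the lactone, and protonolysis of the vinyl–palladium bond by the HCl formed releases the exocyclic C13 methylene and the catalyst. The closest known reaction is the PdCl2/PPh3/SnCl2 cyclocarbonylation of homopropargylic alcohols such as trans-2-ethynylcycloalkanols to α-methylene-γ-butyrolactones. The one ring formed (O6, C6, C7, C11, C12) closes in the 5-exo-dig mode, with O6–C12 and C12–C11 as the new bonds. No stereocentre is created: C6 and C7 are not touched, so the trans relation set in step 12 becomes the trans ring fusion. The step needs chemoselectivity for O6 and for the alkyne: O6 is the only free hydroxyl (O5 is a PMB ether, O8 an angelate), so no six-membered lactone through O5 can form, and the three alkenes and two esters are inert to the neutral medium. Building this Michael acceptor last keeps it away from every basic or nucleophilic reagent of the route.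

Step 22
Reactants: 33 5-O-(4-methoxybenzyl) ether of the target
Product: 34 target CNP0163095.1 (5S,6S,7R,8R)
Conditions: DDQ, CH2Cl2/pH 7 buffer (10:1), 0 °C
Reagents that add atoms: none
Why: Oxidative cleavage of the PMB ether by DDQ (hydride abstraction at the benzylic carbon, then hydrolysis of the oxocarbenium ion) is neutral and touches neither the Michael acceptors, the angelate nor the allylic alcohol that is released.

**Compound list**

1 | methyl (R)-2,2-dimethyl-1,3-dioxolane-4-carboxylate | COC(=O)[C@H]1COC(C)(C)O1 | starting material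
2 | (R)-N-methoxy-N,2,2-trimethyl-1,3-dioxolane-4-carboxamide | CON(C)C(=O)[C@H]1COC(C)(C)O1 | intermediate
3 | 3-bromopropan-1-ol | OCCCBr | starting material
4 | (3-bromopropoxy)(tert-butyl)diphenylsilane | BrCCCO[Si](c1ccccc1)(c1ccccc1)C(C)(C)C | intermediate
5 | {3-[(tert-butyldiphenylsilyl)oxy]propyl}magnesium bromide | Br[Mg]CCCO[Si](c1ccccc1)(c1ccccc1)C(C)(C)C | intermediate
6 | 4-[(tert-butyldiphenylsilyl)oxy]-1-[(4R)-2,2-dimethyl-1,3-dioxolan-4-yl]butan-1-one | O=C(CCCO[Si](c1ccccc1)(c1ccccc1)C(C)(C)C)[C@H]1COC(C)(C)O1 | intermediate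
7 | (4S)-4-{5-[(tert-butyldiphenylsilyl)oxy]pent-1-en-2-yl}-2,2-dimethyl-1,3-dioxolane | C=C(CCCO[Si](c1ccccc1)(c1ccccc1)C(C)(C)C)[C@H]1COC(C)(C)O1 | intermediate
8 | (2S)-6-[(tert-butyldiphenylsilyl)oxy]-3-methylidenehexane-1,2-diol | C=C(CCCO[Si](c1ccccc1)(c1ccccc1)C(C)(C)C)[C@H](O)CO | intermediate
9 | (4S)-4-{5-[(tert-butyldiphenylsilyl)oxy]pent-1-en-2-yl}-2-(4-methoxyphenyl)-1,3-dioxolane, both epimers at the acetal carbon | C=C(CCCO[Si](c1ccccc1)(c1ccccc1)C(C)(C)C)[C@H]1COC(c2ccc(OC)cc2)O1 | intermediate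
10 | (2S)-6-[(tert-butyldiphenylsilyl)oxy]-2-[(4-methoxybenzyl)oxy]-3-methylidenehexan-1-ol | C=C(CCCO[Si](c1ccccc1)(c1ccccc1)C(C)(C)C)[C@H](OCc1ccc(OC)cc1)CO | intermediate
11 | (2S)-6-[(tert-butyldiphenylsilyl)oxy]-2-[(4-methoxybenzyl)oxy]-3-methylidenehexanal | C=C(CCCO[Si](c1ccccc1)(c1ccccc1)C(C)(C)C)[C@H](OCc1ccc(OC)cc1)C=O | intermediate
12 | ethynyltrimethylsilane | C#C[Si](C)(C)C | starting material
13 | lithium (trimethylsilyl)acetylide | [Li]C#C[Si](C)(C)C | intermediate
14 | 1-[(4R)-2,2-dimethyl-1,3-dioxolan-4-yl]-3-(trimethylsilyl)prop-2-yn-1-one | C[Si](C)(C)C#CC(=O)[C@H]1COC(C)(C)O1 | intermediate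
15 | (1S)-1-[(4R)-2,2-dimethyl-1,3-dioxolan-4-yl]-3-(trimethylsilyl)prop-2-yn-1-ol | C[Si](C)(C)C#C[C@H](O)[C@H]1COC(C)(C)O1 | intermediate
16 | (1S)-1-[(4R)-2,2-dimethyl-1,3-dioxolan-4-yl]prop-2-yn-1-ol | C#C[C@H](O)[C@H]1COC(C)(C)O1 | intermediate
17 | (1S)-1-[(4R)-2,2-dimethyl-1,3-dioxolan-4-yl]prop-2-yn-1-yl methanesulfonate | C#C[C@H](OS(C)(=O)=O)[C@H]1COC(C)(C)O1 | intermediate
18 | (aS)-{3-[(4S)-2,2-dimethyl-1,3-dioxolan-4-yl]propa-1,2-dien-1-yl}(ethyl)zinc | [H]C([Zn]CC)=[C@]=C([H])[C@H]1COC(C)(C)O1 | intermediate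
19 | (5S,6S,7S,8S)-1-(tert-butyldiphenylsilyloxy)-7-ethynyl-8,9-(isopropylidenedioxy)-5-(4-methoxybenzyloxy)-4-methylidenenonan-6-ol | C#C[C@H]([C@H]1COC(C)(C)O1)[C@H](O)[C@@H](OCc1ccc(OC)cc1)C(=C)CCCO[Si](c1ccccc1)(c1ccccc1)C(C)(C)C | intermediate
20 | 6-O-tert-butyldimethylsilyl ether of 19 (5S,6S,7R,8S) | C#C[C@H]([C@H]1COC(C)(C)O1)[C@H](O[Si](C)(C)C(C)(C)C)[C@@H](OCc1ccc(OC)cc1)C(=C)CCCO[Si](c1ccccc1)(c1ccccc1)C(C)(C)C | intermediate
21 | (5S,6S,7R,8S)-6-(tert-butyldimethylsilyloxy)-1-(tert-butyldiphenylsilyloxy)-7-ethynyl-5-(4-methoxybenzyloxy)-4-methylidenenonane-8,9-diol | C#C[C@H]([C@H](O)CO)[C@H](O[Si](C)(C)C(C)(C)C)[C@@H](OCc1ccc(OC)cc1)C(=C)CCCO[Si](c1ccccc1)(c1ccccc1)C(C)(C)C | intermediate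
22 | 9-O-(4-toluenesulfonate) of 21 (5S,6S,7R,8S) | C#C[C@H]([C@H](O)COS(=O)(=O)c1ccc(C)cc1)[C@H](O[Si](C)(C)C(C)(C)C)[C@@H](OCc1ccc(OC)cc1)C(=C)CCCO[Si](c1ccccc1)(c1ccccc1)C(C)(C)C | intermediate
23 | angelic acid, (Z)-2-methylbut-2-enoic acid | C/C=C(/C)C(=O)O | starting material
24 | angelic 2,4,6-trichlorobenzoic anhydride | C/C=C(/C)C(=O)OC(=O)c1c(Cl)cc(Cl)cc1Cl | intermediate
25 | 8-O-angelate of 22 (5S,6S,7R,8S) | C#C[C@H]([C@H](OC(=O)/C(C)=C\C)COS(=O)(=O)c1ccc(C)cc1)[C@H](O[Si](C)(C)C(C)(C)C)[C@@H](OCc1ccc(OC)cc1)C(=C)CCCO[Si](c1ccccc1)(c1ccccc1)C(C)(C)C | intermediate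
26 | trimethyl phosphonoacetate | COC(=O)CP(=O)(OC)OC | starting material
27 | sodium salt of trimethyl phosphonoacetate | COC(=O)[CH-]P(=O)(OC)OC.[Na+] | intermediate
28 | C9 iodide corresponding to tosylate 25 (5S,6S,7R,8S) | C#C[C@H]([C@H](OC(=O)/C(C)=C\C)CI)[C@H](O[Si](C)(C)C(C)(C)C)[C@@H](OCc1ccc(OC)cc1)C(=C)CCCO[Si](c1ccccc1)(c1ccccc1)C(C)(C)C | intermediate
29 | C9-alkylated phosphonoacetate: C9 carries CH(CO2Me)P(O)(OMe)2 (C10, both epimers); 8-O-angelate, 6-OTBS, 5-OPMB, 1-OTBDPS, 7-ethynyl, 4-methylidene (5S,6S,7R,8R) | C#C[C@H]([C@H](OC(=O)/C(C)=C\C)CC(C(=O)OC)P(=O)(OC)OC)[C@H](O[Si](C)(C)C(C)(C)C)[C@@H](OCc1ccc(OC)cc1)C(=C)CCCO[Si](c1ccccc1)(c1ccccc1)C(C)(C)C | intermediate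
30 | 1,6-diol obtained from 29 by loss of both silyl groups (5S,6S,7S,8R; both C10 epimers) | C#C[C@H]([C@H](OC(=O)/C(C)=C\C)CC(C(=O)OC)P(=O)(OC)OC)[C@H](O)[C@@H](OCc1ccc(OC)cc1)C(=C)CCCO | intermediate
31 | C1 aldehyde of 30 (5S,6S,7S,8R; both C10 epimers) | C#C[C@H]([C@H](OC(=O)/C(C)=C\C)CC(C(=O)OC)P(=O)(OC)OC)[C@H](O)[C@@H](OCc1ccc(OC)cc1)C(=C)CCC=O | intermediate
32 | methyl (5S,6S,7S,8R)-8-(angeloyloxy)-7-ethynyl-6-hydroxy-5-(4-methoxybenzyloxy)-4-methylidenecyclodec-1(10)-ene-10-carboxylate, ring-cis C1=C10 | C#C[C@@H]1[C@H](OC(=O)/C(C)=C\C)C/C(C(=O)OC)=C\CCC(=C)[C@H](OCc2ccc(OC)cc2)[C@H]1O | intermediate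
33 | 5-O-(4-methoxybenzyl) ether of the target (5S,6S,7R,8R) | C=C1C(=O)O[C@H]2[C@H]1[C@H](OC(=O)/C(C)=C\C)C/C(C(=O)OC)=C\CCC(=C)[C@@H]2OCc1ccc(OC)cc1 | intermediate
34 | CNP0163095.1: methyl (5S,6S,7R,8R)-8-(angeloyloxy)-5-hydroxygermacra-1(10)E,4(15),11(13)-trien-12,6-olid-14-oate | C=C1C(=O)O[C@H]2[C@H]1[C@H](OC(=O)/C(C)=C\C)C/C(C(=O)OC)=C\CCC(=C)[C@@H]2O | target

**Step count.** Total: 22 steps. Longest linear sequence: 18 steps (1 → 2 → 6 → 7 → 8 → 9 → 10 → 11 → 19 → 20 → 21 → 22 → 25 → 29 → 30 → 31 → 32 → 33 → 34).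

**The three steps most likely to fail**

Step 21 (ring carbonylation). The alkoxycarbonyl–palladium species may insert too slowly into the hindered alkyne held on the medium ring, so that hydrochlorination or oligomerisation of the alkyne takes over. The fallback runs from 32 back to 33 and separates halide installation from carbonylation. Bromoboration of the terminal alkyne with B-bromo-9-borabicyclo[3.3.1]nonane (CH2Cl2, 0 °C) followed by protodeboronation with AcOH gives the 2-bromoalkene F1. Pd(PPh3)4, CO (1 atm), Et3N, MeCN at 60 °C then bring about oxidative addition, CO insertion and capture of the acylpalladium by O6 (intramolecular alkoxycarbonylation of a vinyl halide), which gives 33.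

Step 20 (ring closure). Intermolecular olefination may outrun closure of the ten-membered ring and give the cyclic dimer and oligomers. The fallback runs from 31 back to 32 and closes the same C1=C10 bond by ring-closing metathesis. Wittig methylenation of the aldehyde (excess Ph3P=CH2, THF, −78 °C; the phosphonate is only deprotonated and is recovered on work-up) gives the terminal olefin F2. Horner–Wadsworth–Emmons reaction of F2 with aqueous formaldehyde (K2CO3, THF) gives the 2-substituted acrylate F3. Me3SiOTf, Et3N and catalytic Zn(OTf)2 silylate the alkyne C–H and O6 to give the bis-silyl triene F4, which hides the terminal alkyne from the ruthenium carbene. The second-generation Hoveyda–Grubbs catalyst (toluene, 80 °C, high dilution) should then close the ring with loss of ethene to the silylated cyclodecene F5. Bu4NF/AcOH removes both trimethylsilyl groups and returns 32.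

Step 12 (fragment coupling). Facial selectivity at the aldehyde may be lost: the cyclic transition state may follow the Felkin preference of the α-alkoxy aldehyde instead of the chelate and the anti preference of the reagent, so that 19 is accompanied or replaced by its C6 epimer (C7 is fixed by the reagent in either case). The fallback runs from 19, taken as the C6 epimer mixture, back to 19. Dess–Martin oxidation gives the C6 ketone F6. Reduction with K[s-Bu3BH] (THF, −78 °C), now under Felkin–Anh control by the C5 ether (hydride anti to the C5–O bond), should give the 5,6-syn alcohol, which is 19.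

**Further compounds**

F1 | step 21 | 2-bromoalkene: 32 with the ethynyl group replaced by 1-bromovinyl (5S,6S,7S,8R) | C=C(Br)[C@@H]1[C@H](OC(=O)/C(C)=C\C)C/C(C(=O)OC)=C\CCC(=C)[C@H](OCc2ccc(OC)cc2)[C@H]1O
F2 | step 20 | terminal olefin: 31 with the C1 formyl group converted to vinyl (both C10 epimers) | C#C[C@H]([C@H](OC(=O)/C(C)=C\C)CC(C(=O)OC)P(=O)(OC)OC)[C@H](O)[C@@H](OCc1ccc(OC)cc1)C(=C)CCC=C
F3 | step 20 | 2-substituted acrylate: F2 with C10 converted to C(=CH2)CO2Me | C#C[C@H]([C@H](OC(=O)/C(C)=C\C)CC(=C)C(=O)OC)[C@H](O)[C@@H](OCc1ccc(OC)cc1)C(=C)CCC=C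
F4 | step 20 | bis-silyl triene: F3 silylated at C13 and at O6 | C[Si](C)(C)C#C[C@H]([C@H](OC(=O)/C(C)=C\C)CC(=C)C(=O)OC)[C@H](O[Si](C)(C)C)[C@@H](OCc1ccc(OC)cc1)C(=C)CCC=C
F5 | step 20 | silylated cyclodecene: 32 carrying trimethylsilyl groups at C13 and O6 | C[Si](C)(C)C#C[C@@H]1[C@H](OC(=O)/C(C)=C\C)C/C(C(=O)OC)=C\CCC(=C)[C@H](OCc2ccc(OC)cc2)[C@H]1O[Si](C)(C)C
F6 | step 12 | C6 ketone of 19 (5S,7R,8S) | C#C[C@H]([C@H]1COC(C)(C)O1)C(=O)[C@@H](OCc1ccc(OC)cc1)C(=C)CCCO[Si](c1ccccc1)(c1ccccc1)C(C)(C)C
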